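The ring is numbered as follows: C1 bears C7H2OH, C2 is the ketone, C3 carries the tiglate, C4 the isopropyl group (C8), C5 the angelate, and C6 is the vinylic CH. The carbocycle is cut at C2–C3 and C4–C5. Two features of the ring justify this cut. C2 and C5 flank the C1=C6 alkene as the termini of a diene would. The C3/C4-trans, C4/C5-cis triad is what an endo [4+2] union of two E-configured partners produces. One catalytic enantioselective Diels–Alder reaction therefore creates the ring, both bonds and all three stereocentres. Its precursors are an (E)-1-silyloxy-3-(silyloxymethyl)buta-1,3-diene (C5, C6, C1, C2, C7) and (E)-4-tigloyloxybut-3-en-2-one (C3, C4, C8), whose acetyl group later becomes isopropyl.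

Key step: step 6

Assumption: the absolute sense of step 6 is assigned from the usual picture of enone–oxazaborolidinium complexes, which points to the salt derived from (S)-α,α-diphenylprolinol; if the first adduct proved antipodal, the equally available (R)-amino alcohol would be used with nothing else changed.

**Step 1**
Reactants: 1 hydroxyacetone
Product: 2 1-(tert-butyldiphenylsilyloxy)propan-2-one
Conditions: tBuPh2SiCl, imidazole, CH2Cl2, 0 °C → rt
Reagents that add atoms: tert-butyldiphenylsilyl chloride, CC(C)(C)[Si](Cl)(c1ccccc1)c1ccccc1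
Why: Silyl ether formation (substitution at silicon, with imidazole as base and activator) masks the C7 oxygen with a group that tolerates hydride, Lewis acid, mild acid and hexavalent chromium and leaves only with fluoride at the end.

**Step 2**
Reactants: 2 1-(tert-butyldiphenylsilyloxy)propan-2-one; 3 diethyl (cyanomethyl)phosphonate
Product: 4 4-(tert-butyldiphenylsilyloxy)-3-methylbut-2-enenitrile (E/Z mixture)
Conditions: NaH, THF, 0 °C → rt
Reagents that add atoms: none
Why: Horner–Wadsworth–Emmons olefination of the ketone adds C6 and C5 in one operation, and the E/Z mixture is harmless because C1 loses its geometrical descriptor when the diene is formed.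

**Step 3**
Reactants: 4 4-(tert-butyldiphenylsilyloxy)-3-methylbut-2-enenitrile
Product: 6 4-(tert-butyldiphenylsilyloxy)-3-methylbut-2-enal (E/Z mixture), via N-diisobutylaluminio aldimine 5 (not isolated)
Conditions: iBu2AlH, toluene, −78 °C; then 1 M aq. HCl, 0 °C
Reagents that add atoms: water, O (supplies the aldehyde oxygen); diisobutylaluminium hydride, CC(C)C[AlH]CC(C)C (its aluminium stays only in 5)
Why: Partial reduction of a nitrile delivers one hydride to give aldimine 5, which resists further reduction at low temperature and is hydrolysed to the enal on acidic work-up while the silyl ether stays inert.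

**Step 4**
Reactants: 6 4-(tert-butyldiphenylsilyloxy)-3-methylbut-2-enal
Product: 7 (E)-1-(tert-butyldimethylsilyloxy)-3-[(tert-butyldiphenylsilyloxy)methyl]buta-1,3-diene
Conditions: tBuMe2SiOSO2CF3, Et3N, Et2O, 0 °C → rt
Reagents that add atoms: tert-butyldimethylsilyl trifluoromethanesulfonate, CC(C)(C)[Si](C)(C)OS(=O)(=O)C(F)(F)F
Why: Soft vinylogous enolisation (silyl dienol ether formation) gives an s-trans O-silyl oxocarbenium ion from which Et3N takes a proton of the open C2 methyl group rather than of the C7 methylene shielded by tert-butyldiphenylsilyl, so the E dienol ether should result, and any Z isomer cannot reach the s-cis form and stays a spectator in step 6.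

**Step 5**
Reactants: 8 tiglic acid; 9 but-3-yn-2-one
Product: 10 (E)-3-oxobut-1-en-1-yl (E)-2-methylbut-2-enoate
Conditions: 1,4-diazabicyclo[2.2.2]octane (5 mol %), CH2Cl2, 0 °C
Reagents that add atoms: none
Why: Amine-catalysed conjugate addition of the carboxylic acid to the ynone (oxa-Michael addition–elimination through a β-ammonium enone) gives the thermodynamically preferred E enol ester with full atom economy and leaves the tiglate double bond untouched.

**Step 6**
Reactants: 7 (E)-1-(tert-butyldimethylsilyloxy)-3-[(tert-butyldiphenylsilyloxy)methyl]buta-1,3-diene; 10 (E)-3-oxobut-1-en-1-yl (E)-2-methylbut-2-enoate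
Product: 11 (1S,5S,6R)-6-acetyl-5-(tert-butyldimethylsilyloxy)-3-[(tert-butyldiphenylsilyloxy)methyl]cyclohex-3-en-1-yl (E)-2-methylbut-2-enoate (route locants 3S,4R,5S; 3,4-trans, 4,5-cis)
Conditions: (S)-3,3-diphenyl-1-(2-methylphenyl)tetrahydro-1H,3H-pyrrolo[1,2-c][1,3,2]oxazaborole (C24H24BNO, 20 mol %) + HN(SO2CF3)2 (17 mol %), CH2Cl2, −25 °C; then 10, 7 (1.5 equiv), −78 → −40 °C; Et3N quench
Reagents that add atoms: none
Why: The N-protonated oxazaborolidine binds the acetyl oxygen of 10 through boron, lowers its LUMO and triggers a concerted but asynchronous suprafacial [π4s+π2s] cycloaddition in which C2–C3 forms ahead of C4–C5, the closest known reaction type being the oxazaborolidinium-catalysed enantioselective Diels–Alder reaction of acyclic enones with silyloxydienes. The six-membered carbocycle closes in an intermolecular 4+2 mode, both σ-bonds forming in the same step on one face of each partner while the remaining π-bond settles at C1=C6. At C3 and C4 the E geometry of 10 becomes the trans relation, and the absolute sense comes from the catalyst, which holds the s-trans enone (boron on the oxygen lone pair syn to C4–H, that C–H against the ring oxygen) in front of one phenyl group so that only the Si faces of C3 and C4 stay open. At C5 the E-configured silyloxy terminus of 7, combined with the endo position of the boron-bound acetyl group, places O5 cis to C8. The required regioselectivity (acetyl ortho to the silyloxy carbon and para to C1) is secured by the oxygen donor at C5 and the alkyl branch at C1, which both raise the HOMO coefficient at C2 and match it with the electrophilic oxygen-bearing C3. Chemoselectivity rests on the bulky tert-butyldimethylsilyl group and on keeping the oxazaborolidine in slight excess over the acid, which suppress silyl transfer and the racemic channel it would open, while the hindered, unactivated tiglate alkene cannot compete as dienophile.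

**Step 7**
Reactants: 11 Diels–Alder adduct
Product: 12 (1S,5S,6R)-5-(tert-butyldimethylsilyloxy)-3-[(tert-butyldiphenylsilyloxy)methyl]-6-(prop-1-en-2-yl)cyclohex-3-en-1-yl (E)-2-methylbut-2-enoate
Conditions: Cp2TiMe2 (2 equiv), toluene, 65 °C, dark
Reagents that add atoms: dimethyltitanocene Cp2TiMe2, C[Ti+2]C.c1cc[cH-]c1.c1cc[cH-]c1
Why: In the Petasis methylenation, thermally formed Cp2Ti=CH2 undergoes [2+2] cycloaddition and cycloreversion with the ketone, and because it is non-basic C4 should not epimerise, O3 and O5 should not be lost by β-elimination, and the methyl ketone should react well before the hindered conjugated ester.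

**Step 8**
Reactants: 12 isopropenyl compound
Product: 13 (1S,5S,6R)-5-(tert-butyldimethylsilyloxy)-3-[(tert-butyldiphenylsilyloxy)methyl]-6-isopropylcyclohex-3-en-1-yl (E)-2-methylbut-2-enoate
Conditions: H2 (1 atm), RhCl(PPh3)3 (10 mol %), toluene–EtOH, rt
Reagents that add atoms: none
Why: Homogeneous hydrogenation with RhCl(PPh3)3 discriminates by steric access, so only the 1,1-disubstituted isopropenyl alkene is saturated while the trisubstituted C1=C6 and tiglate alkenes remain.

**Step 9**
Reactants: 13 isopropyl compound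
Product: 14 (1S,5S,6S)-3-[(tert-butyldiphenylsilyloxy)methyl]-5-hydroxy-6-isopropylcyclohex-3-en-1-yl (E)-2-methylbut-2-enoate
Conditions: camphor-10-sulfonic acid (10 mol %), MeOH–CH2Cl2, 0 °C → rt
Reagents that add atoms: none
Why: Acid-catalysed methanolysis of silyl ethers is far faster for tert-butyldimethylsilyl than for tert-butyldiphenylsilyl, so only O5 is freed, and the tiglate cannot migrate because O3 and O5 lie on opposite ring faces.

**Step 10**
Reactants: 14 C5 alcohol; 15 angelic acid; 16 2,4,6-trichlorobenzoyl chloride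
Product: 18 (1S,5S,6R)-3-[(tert-butyldiphenylsilyloxy)methyl]-6-isopropyl-5-[(Z)-2-methylbut-2-enoyloxy]cyclohex-3-en-1-yl (E)-2-methylbut-2-enoate, via angelic 2,4,6-trichlorobenzoic anhydride 17 (not isolated)
Conditions: 15, 16, Et3N, toluene, rt; then 14, 80 °C
Reagents that add atoms: none
Why: In this Yamaguchi-type mixed-anhydride esterification the alcohol attacks the angeloyl carbonyl of 17 because two ortho chlorines block the aroyl carbonyl, omitting nucleophilic pyridine catalysts avoids the addition–elimination that turns angelate into tiglate, and C5 keeps its configuration since its C–O bond is untouched.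

**Step 11**
Reactants: 18 C5 angelate C3 tiglate diester
Product: 19 (1R,5S,6S)-3-[(tert-butyldiphenylsilyloxy)methyl]-6-isopropyl-5-[(Z)-2-methylbut-2-enoyloxy]-2-oxocyclohex-3-en-1-yl (E)-2-methylbut-2-enoate
Conditions: CrO3, 3,5-dimethylpyrazole, CH2Cl2, −20 °C
Reagents that add atoms: chromium trioxide CrO3, O=[Cr](=O)=O
Why: Allylic oxidation with the CrO3–3,5-dimethylpyrazole complex (hexavalent chromium) should convert the only allylic ring methylene, C2, into the ketone, because its pseudoaxial C–H is aligned with the π-system, C5–H is pseudoequatorial and deactivated by its acyloxy group, C7–H is shielded by the bulky silyl group, and the two enoate alkenes are electron-poor.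

**Step 12**
Reactants: 19 silyl-protected enone
Product: 20 target, (1R,5S,6S)-3-(hydroxymethyl)-6-isopropyl-5-[(Z)-2-methylbut-2-enoyloxy]-2-oxocyclohex-3-en-1-yl (E)-2-methylbut-2-enoate (route locants 3R,4S,5S)
Conditions: HF·pyridine, pyridine, THF, 0 °C → rt
Reagents that add atoms: none
Why: Fluoride-induced desilylation in a mildly acidic medium frees the C7 alcohol without enolising the ketone, so C3 is not epimerised and neither ester migrates or isomerises.

**Compound list**

| No. | Name | SMILES | Role |
|---|---|---|---|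
| 1 | hydroxyacetone | CC(=O)CO | starting material |
| 2 | 1-(tert-butyldiphenylsilyloxy)propan-2-one | CC(=O)CO[Si](c1ccccc1)(c1ccccc1)C(C)(C)C | intermediate |
| 3 | diethyl (cyanomethyl)phosphonate | CCOP(=O)(CC#N)OCC | starting material |
| 4 | 4-(tert-butyldiphenylsilyloxy)-3-methylbut-2-enenitrile, E/Z mixture | CC(=CC#N)CO[Si](c1ccccc1)(c1ccccc1)C(C)(C)C | intermediate |
| 5 | N-diisobutylaluminio aldimine of 6, not isolated | CC(=CC=N[Al](CC(C)C)CC(C)C)CO[Si](c1ccccc1)(c1ccccc1)C(C)(C)C | intermediate |
| 6 | 4-(tert-butyldiphenylsilyloxy)-3-methylbut-2-enal, E/Z mixture | CC(=CC=O)CO[Si](c1ccccc1)(c1ccccc1)C(C)(C)C | intermediate |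
| 7 | (E)-1-(tert-butyldimethylsilyloxy)-3-[(tert-butyldiphenylsilyloxy)methyl]buta-1,3-diene | CC(C)(C)[Si](C)(C)O/C=C/C(=C)CO[Si](c1ccccc1)(c1ccccc1)C(C)(C)C | intermediate |
| 8 | tiglic acid | C/C=C(\C)C(=O)O | starting material |
| 9 | but-3-yn-2-one | CC(=O)C#C | starting material |
| 10 | (E)-3-oxobut-1-en-1-yl (E)-2-methylbut-2-enoate | CC(=O)/C=C/OC(=O)/C(C)=C/C | intermediate |
| 11 | Diels–Alder adduct (C4 acetyl, C3 tiglate, C5 OTBS, C7 OTBDPS) | CC(C)(C)[Si](C)(C)O[C@H]1C=C(CO[Si](c2ccccc2)(c2ccccc2)C(C)(C)C)C[C@H](OC(=O)/C(C)=C/C)[C@H]1C(C)=O | intermediate |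
| 12 | isopropenyl compound | CC(C)(C)[Si](C)(C)O[C@H]1C=C(CO[Si](c2ccccc2)(c2ccccc2)C(C)(C)C)C[C@H](OC(=O)/C(C)=C/C)[C@H]1C(C)=C | intermediate |
| 13 | isopropyl compound | CC(C)(C)[Si](C)(C)O[C@H]1C=C(CO[Si](c2ccccc2)(c2ccccc2)C(C)(C)C)C[C@H](OC(=O)/C(C)=C/C)[C@H]1C(C)C | intermediate |
| 14 | C5 alcohol | O[C@H]1C=C(CO[Si](c2ccccc2)(c2ccccc2)C(C)(C)C)C[C@H](OC(=O)/C(C)=C/C)[C@H]1C(C)C | intermediate |
| 15 | angelic acid | C/C=C(/C)C(=O)O | starting material |
| 16 | 2,4,6-trichlorobenzoyl chloride | O=C(Cl)c1c(Cl)cc(Cl)cc1Cl | starting material |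
| 17 | angelic 2,4,6-trichlorobenzoic anhydride, not isolated | C/C=C(/C)C(=O)OC(=O)c1c(Cl)cc(Cl)cc1Cl | intermediate |
| 18 | C5 angelate C3 tiglate diester | C/C=C(/C)C(=O)O[C@H]1C=C(CO[Si](c2ccccc2)(c2ccccc2)C(C)(C)C)C[C@H](OC(=O)/C(C)=C/C)[C@H]1C(C)C | intermediate |
| 19 | silyl-protected enone | C/C=C(/C)C(=O)O[C@H]1C=C(CO[Si](c2ccccc2)(c2ccccc2)C(C)(C)C)C(=O)[C@H](OC(=O)/C(C)=C/C)[C@H]1C(C)C | intermediate |
| 20 | CNP0293256.3 | C/C=C(/C)C(=O)O[C@H]1C=C(CO)C(=O)[C@H](OC(=O)/C(C)=C/C)[C@H]1C(C)C | target |

**Step count**
- Total: 12 steps.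
- Longest linear sequence: 11 steps (1, 2, 3, 4, 6, 7, 8, 9, 10, 11, 12).

**Steps most likely to fail**

**Step 6.**
- What may go wrong: the push–pull enone may react too slowly. Acid-induced decay of the dienol ether could then take over. So could conjugate addition followed by expulsion of tiglate, hetero-cycloaddition across the enone oxygen, or silyl transfer to the counter-ion, which opens a racemic channel. Poor facial or endo selectivity would be the milder form of failure.
- Fallback: chirality is taken from a resolution instead of a catalyst. Setting out from 7 and 10, the uncatalysed cycloaddition (toluene, 2,6-di-tert-butyl-4-methylphenol, 110 °C, or 12 kbar in CH2Cl2 at rt) should give the racemic endo adduct F1. The conditions of steps 7, 8 and 9 then carry it through the racemic isopropenyl compound F2 and the racemic isopropyl compound F3 to the racemic alcohol F4. Addition of F4 to (R)-1-(naphthalen-1-yl)ethyl isocyanate (4-(dimethylamino)pyridine, toluene, 80 °C) gives the carbamate of 14 F5 and the carbamate of the enantiomer of 14 F6, which are separated by chromatography. HSiCl3/Et3N in CH2Cl2 at rt cleaves F5 without touching the esters, and the route is rejoined at 14.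

**Step 11.**
- What may go wrong: hydrogen abstraction gives an allyl radical spread over C2, C1 and C6 that can take up oxygen at C6, which transposes the enone. Attack at C7–H or C5–H would cost the silyl ether or the angelate.
- Fallback: setting out from 18, oxygen is introduced by a pericyclic sequence whose regiochemistry is fixed by its mechanism. This is a Riley oxidation with SeO2 (catalytic) and tBuOOH in CH2Cl2 at rt. An ene reaction bonds selenium to the less substituted C6, and a [2,3]-sigmatropic shift then returns the alkene to C1=C6. It should give the C2 allylic alcohol F7 (either epimer). Dess–Martin oxidation (NaHCO3, CH2Cl2) converts F7 into 19.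

**Step 7.**
- What may go wrong: at 65 °C the doubly β-oxygenated ketone may undergo β-elimination at O3 or O5 or epimerise at C4, and the tiglate carbonyl may be methylenated in competition.
- Fallback: a two-stage Peterson olefination at low temperature. Setting out from 11, Me3SiCH2Li/CeCl3 (THF, −78 °C) acts as a non-basic organocerium reagent that should add only to the ketone, giving the β-hydroxysilane F8. Catalytic camphor-10-sulfonic acid in CH2Cl2 at 0 °C then triggers the anti-elimination, which leads to 12.

**Further compounds**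
F1 | step 6 | racemic endo adduct (11 and its enantiomer) | CC(C)(C)[Si](C)(C)O[C@H]1C=C(CO[Si](c2ccccc2)(c2ccccc2)C(C)(C)C)C[C@H](OC(=O)/C(C)=C/C)[C@H]1C(C)=O.CC(C)(C)[Si](C)(C)O[C@@H]1C=C(CO[Si](c2ccccc2)(c2ccccc2)C(C)(C)C)C[C@@H](OC(=O)/C(C)=C/C)[C@@H]1C(C)=O
F2 | step 6 | racemic isopropenyl compound (12 and its enantiomer) | CC(C)(C)[Si](C)(C)O[C@H]1C=C(CO[Si](c2ccccc2)(c2ccccc2)C(C)(C)C)C[C@H](OC(=O)/C(C)=C/C)[C@H]1C(C)=C.CC(C)(C)[Si](C)(C)O[C@@H]1C=C(CO[Si](c2ccccc2)(c2ccccc2)C(C)(C)C)C[C@@H](OC(=O)/C(C)=C/C)[C@@H]1C(C)=C
F3 | step 6 | racemic isopropyl compound (13 and its enantiomer) | CC(C)(C)[Si](C)(C)O[C@H]1C=C(CO[Si](c2ccccc2)(c2ccccc2)C(C)(C)C)C[C@H](OC(=O)/C(C)=C/C)[C@H]1C(C)C.CC(C)(C)[Si](C)(C)O[C@@H]1C=C(CO[Si](c2ccccc2)(c2ccccc2)C(C)(C)C)C[C@@H](OC(=O)/C(C)=C/C)[C@@H]1C(C)C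
F4 | step 6 | racemic alcohol (14 and its enantiomer) | O[C@H]1C=C(CO[Si](c2ccccc2)(c2ccccc2)C(C)(C)C)C[C@H](OC(=O)/C(C)=C/C)[C@H]1C(C)C.O[C@@H]1C=C(CO[Si](c2ccccc2)(c2ccccc2)C(C)(C)C)C[C@@H](OC(=O)/C(C)=C/C)[C@@H]1C(C)C
F5 | step 6 | carbamate of 14 with (R)-1-(naphthalen-1-yl)ethyl isocyanate | C[C@@H](NC(=O)O[C@H]1C=C(CO[Si](c2ccccc2)(c2ccccc2)C(C)(C)C)C[C@H](OC(=O)/C(C)=C/C)[C@H]1C(C)C)c1cccc2ccccc12
F6 | step 6 | carbamate of the enantiomer of 14 with (R)-1-(naphthalen-1-yl)ethyl isocyanate | C[C@@H](NC(=O)O[C@@H]1C=C(CO[Si](c2ccccc2)(c2ccccc2)C(C)(C)C)C[C@@H](OC(=O)/C(C)=C/C)[C@@H]1C(C)C)c1cccc2ccccc12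
F7 | step 11 | C2 allylic alcohol (C2 either epimer) | C/C=C(/C)C(=O)O[C@H]1C=C(CO[Si](c2ccccc2)(c2ccccc2)C(C)(C)C)C(O)[C@H](OC(=O)/C(C)=C/C)[C@H]1C(C)C
F8 | step 7 | β-hydroxysilane (C8 either epimer) | CC(C)(C)[Si](C)(C)O[C@H]1C=C(CO[Si](c2ccccc2)(c2ccccc2)C(C)(C)C)C[C@H](OC(=O)/C(C)=C/C)[C@H]1C(C)(O)C[Si](C)(C)C
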